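## The problem

Compound 18 is a 2,3-dihydrobenzofuran: a benzene ring A fused to a dihydrofuran ring B. C2 carries a 3-oxoprop-1-en-2-yl group (an α-substituted acrolein), C3 a tiglate, and C5, para to the ring oxygen, an (R)-1-(tigloyloxy)ethyl chain. C2 (R) and C3 (S) are adjacent and trans, so one stereospecific event can relate them. The side-chain carbinol carbon lies across the arene from them and can only be set by a reagent. The fragile parts are the enal, a Michael acceptor whose exo-methylene can slip into conjugation with C2, and the two benzylic ester C–O bonds, both activated towards ionisation by the ring oxygen. Loss of tiglic acid across C2–C3 would also aromatise ring B to a benzofuran. The tiglates have allylic methyl groups of their own, which a late allylic oxidation must leave alone. The feature that opens the structure is the pattern around O1: the C2 branch is a 2-propenyl unit bound through its central carbon, O1 sits on C2, and a second oxygen sits on C3. Moving O1 from C2 to the central branch carbon turns ring B into a 2,2-dimethylchroman oxygenated at C3 and C4, whose two methyl groups are equivalent and whose stereocentres derive from a chromene double bond.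

## Retrosynthesis

**18 ⇒ 16.** The aldehyde oxygen is removed first. The enal is traced to the allylic methyl of the isopropenyl group in bis-tiglate 16, with primary allylic alcohol 17 as the stage between. Introducing this oxygen earlier would make the two substituents on the quaternary chroman carbon unequal and would place an electron-withdrawing group next to the cation of the key step. An enal would also not survive hydride, fluoride or acyl-transfer catalysts. Compound 16 has no Michael acceptor and is one oxidation level simpler. The forward oxidation must choose the methyl of the 1,1-disubstituted alkene over the allylic methyls of two ester-conjugated alkenes and over the C2 methine.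

**16 ⇒ 13 + 14.** Both acyl C–O bonds are cut together, since the two esters are identical. Carrying an ester through the key step is rejected: an acyloxy group next to the leaving group would participate, and a side-chain ester would be exposed to triflic conditions. Diol 13 is ten carbons smaller, and tiglic acid 14 is commercial. The forward acylation, through mixed anhydride 15, must form O–acyl bonds without breaking either benzylic C–O bond.

**13 ⇒ 12 ⇒ 11.** The Si–O bond and then the carbinol C–H bond of the side chain are cut, leading to aryl methyl ketone 11. The remote centre needs reagent control, and an aryl methyl ketone is a good substrate for catalytic asymmetric reduction. The acetyl group is also a robust spectator that can be carried from the first step. The forward reduction must give the (R)-alcohol and leave the isopropenyl group alone.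

**11 ⇒ 9 (key disconnection).** The O1–C2 bond of ring B is cut and the oxygen is reattached to the central carbon of the isopropenyl group, which becomes the gem-dimethyl carbon of chromanol 9. In the forward sense this runs through triflate 10. Compared with cutting C2–C3 or the arene bonds, this cut places both ring stereocentres in a six-membered ring, where they derive from a cis-alkene. The three-carbon branch becomes part of a ring that forms in one thermal cascade. The forward step must invert the carbinol carbon cleanly and favour the oxygen shift over other cationic pathways.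

**9 ⇒ 8 ⇒ 7.** The Si–O bond at C4 is cut, then the C4–OH bond of trans-diol 8, leading to cis-fused epoxide 7. The trans arrangement required by the key step is the signature of anti opening of an epoxide at its benzylic carbon. A cis-diol from dihydroxylation would end as the cis-dihydrobenzofuran and is excluded. The forward steps must invert C4 and silylate the C4 hydroxyl in preference to the C3 hydroxyl.

**7 ⇒ 6.** The two epoxide C–O bonds are cut to give achiral chromene 6. 2,2-Dimethylchromenes are among the best substrates for Mn(salen)-catalysed epoxidation, so both ring stereocentres come from this one catalytic step.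

**6 ⇒ 3 ⇒ 1 + 2.** The pyran ring is opened at the aryl–C4 bond through the aryl propargyl ether rearrangement (via 4 and 5), and ether 3 is cut at its O–C bond. 4-Hydroxyacetophenone 1 supplies the arene with the acetyl group para to oxygen. 3-Chloro-3-methylbut-1-yne 2 supplies the five carbons that end as C2, C3 and the branch.

## Roads not taken

**Alternative 1:** Three bonds of ring A (C3a–C7a, C4–C5, C6–C7) are cut, so rings A and B form together. In the forward step, diyne A2 (a silyl ynol ether tethered through O1–C2–C3 to a propargylic tiglate) and (R)-but-3-yn-2-yl tiglate A3 cyclotrimerise under RhCl(PPh3)3 (monovalent rhodium) to give arene A1.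
- Merits: it is the most convergent plan. The side-chain stereocentre is bought with A3 instead of being made by asymmetric catalysis, which is better than the chosen plan at that centre. Both esters and the oxidised branch are in place before the key step.
- Weak points: A2 holds both ring stereocentres in an acyclic anti-dioxygenated unit and needs an asymmetric synthesis about as long as the whole chromene sequence. Ynol ethers of secondary alcohols with β-hydrogens fragment to ketene and alkene on heating. Propargylic esters are prone to metal-promoted acyloxy migration. The regiochemistry of alkyne uptake depends on the triethylsilyl group, whose removal from C7 of A1 needs acid or fluoride on a molecule with two ionisable benzylic esters.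
- Comparison: the chosen plan is linear, but every stereocentre comes from a reaction class of high reliability and no steering group has to be removed.

**Alternative 2:** The C2–C3 bond is cut. In the forward step the γ-aryloxy-β-methylallyl boronate A5 adds through its oxygen-bearing carbon to the ortho aldehyde and gives hydroxy ketone A4 directly.
- Merits: it is the shortest route to the nucleus. A4 needs no protecting group and is one reduction away from diol 13. If A4 were available trans and enantiopure, this road would beat the chosen one by several steps.
- Weak points: A5 carries no stereochemical information. The allylation runs through a six-membered boron transition state fused to the forming five-membered ring, so the relative configuration is set by that constraint and the trans-2,3 outcome is not assured. Enantiocontrol would have to be imposed on a fast intramolecular background reaction. A5 is also an enol ether of defined geometry that must be made in the presence of the aldehyde it attacks.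
- Comparison: the chosen plan sets absolute configuration with an epoxidation for which the substrate class is ideal, and relative configuration by two stereospecific displacements.

**Alternative 3:** C7–C7a and C3a–C4 are cut, so ring A is grown on a ring B taken from 2-deoxy-D-ribonolactone. Silyl ketene acetal A8 adds as dienophile to 5-acetyl-2H-pyran-2-one A7, and loss of CO2 and trimethylsilanol gives A6.
- Merits: both ring B stereocentres come from the chiral pool, which is more secure than any catalyst, and the acetyl group arrives correctly placed with the pyrone.
- Weak points: A8 is the enol derivative of a lactone with a β-silyloxy group, and enolising such lactones invites β-elimination to the butenolide, which erases C3. The cycloadduct must expel silanol and not the ring oxygen. C2 of A6 carries an alkyne, and converting it to the 1-formylvinyl branch needs Markovnikov carbon–carbon chemistry of several steps, on top of the sugar-to-alkyne homologation.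
- Comparison: the chosen plan creates the branch with the right carbon skeleton in the key step itself and is shorter overall.

Key step: step 6

Remark: chroman numbering is used for compounds 6–10 and benzofuran numbering from 11 on; chroman C3 and C4 become benzofuran C2 and C3.

## Route

Step 1
Reactants: 1 4-hydroxyacetophenone; 2 3-chloro-3-methylbut-1-yne
Product: 3 1-[4-(2-methylbut-3-yn-2-yloxy)phenyl]ethanone
Conditions: CuCl2·2H2O (cat.), DBU, MeCN, 0 °C
Reagents that add atoms: none
Why: Copper-catalysed O-propargylation of a phenol with a tertiary propargylic chloride; the copper acetylide ionises to an allenylidene-type electrophile that the phenoxide captures at the tertiary carbon, which works for electron-poor phenols where plain carbonate alkylation is slow.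

Step 2
Reactants: 3
Product: 6 1-(2,2-dimethyl-2H-chromen-6-yl)ethanone, via allenylphenol 4 (not isolated), via quinone methide 5 (not isolated)
Conditions: 1,2-dichlorobenzene, 180 °C
Reagents that add atoms: none
Why: Thermal aryl propargyl ether rearrangement: aromatic Claisen shift and tautomerisation give 4, a 1,5-hydrogen shift gives 5, and 6π-oxa-electrocyclisation closes the pyran ring; the acetyl group blocks the para position, so only the ortho course is open.

Step 3
Reactants: 6
Product: 7 1-[(3R,4R)-3,4-epoxy-2,2-dimethylchroman-6-yl]ethanone
Conditions: (R,R)-Mn(salen)Cl [salen = N,N'-bis(3,5-di-tert-butylsalicylidene)cyclohexane-1,2-diaminate] (5 mol%), mCPBA, NMO, CH2Cl2, −78 °C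
Reagents that add atoms: meta-chloroperoxybenzoic acid (mCPBA), O=C(OO)c1cccc(Cl)c1
Why: Jacobsen epoxidation of a cis-disubstituted, aryl-conjugated alkene, for which 2,2-dimethylchromenes are a favoured substrate class; the (R,R)-ligand on the oxo-manganese species (made from the trivalent manganese precatalyst) should deliver oxygen to the face that gives the (3R,4R)-epoxide, and the low-temperature peracid protocol avoids hypochlorite in the presence of the methyl ketone.

Step 4
Reactants: 7
Product: 8 1-[(3R,4S)-3,4-dihydroxy-2,2-dimethylchroman-6-yl]ethanone
Conditions: HClO4 (cat.), THF/H2O, 0 °C to rt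
Reagents that add atoms: water, O
Why: Acid-catalysed epoxide hydrolysis; water attacks the benzylic C4 with inversion while the C3–O bond is untouched, giving the trans-(3R,4S)-diol, and the acetyl group para to the ring oxygen tempers benzylic cation character so the opening stays anti.

Step 5
Reactants: 8
Product: 9 1-[(3R,4S)-4-(tert-butyldimethylsilyloxy)-3-hydroxy-2,2-dimethylchroman-6-yl]ethanone
Conditions: TBSCl (1.1 equiv), imidazole, DMF, 0 °C
Reagents that add atoms: tert-butyldimethylsilyl chloride (TBSCl), CC(C)(C)[Si](C)(C)Cl
Why: Sterically controlled monosilylation of a diol; the C3 hydroxyl is neopentyl-type and gauche to both methyl groups of C2, whereas the benzylic C4 hydroxyl is more accessible and more acidic, so a bulky silyl chloride should react at C4.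

Step 6
Reactants: 9
Product: 11 1-[(2R,3S)-3-(tert-butyldimethylsilyloxy)-2-(prop-1-en-2-yl)-2,3-dihydrobenzofuran-5-yl]ethanone, via triflate 10 (not isolated)
Conditions: Tf2O, 2,6-di-tert-butyl-4-methylpyridine, CH2Cl2, −78 °C to rt
Reagents that add atoms: none
Why: Triflic anhydride and the hindered pyridine convert the C3 hydroxyl of 9 into triflate 10, in whose diequatorial half-chair the ring O1–C2 bond lies antiperiplanar to the C3–OTf bond. As triflate departs, O1 bridges to C3 from the rear through an oxiranium-like transition state (a 3-exo-tet attack of the ring oxygen) and its bond to the gem-dimethyl carbon breaks, so the six-membered pyran contracts to the five-membered dihydrofuran ring B and the O1–C2 bond of the benzofuran is formed. The tertiary cation left at the former chroman C2 loses a methyl proton to the base and becomes the isopropenyl group. The closest known reaction type is the ring contraction of 3-sulfonyloxy or DAST-activated 3-hydroxy-2,2-dimethylchromans to 2-isopropenyl- or 2-(2-substituted-propan-2-yl)-2,3-dihydrobenzofurans by 1,2-oxygen shift, a heteroatom version of the Wagner–Meerwein shift. The new stereocentre, C2 of 11, is the former C3 and is set by inversion at the migration terminus (substrate control, stereospecific), while the silyloxy carbon is untouched, so trans-(3R,4S)-9 should give trans-(2R,3S)-11. The step needs the oxygen shift to win over a 1,2-shift of the aryl carbon C4a (whose bond to C4 is also antiperiplanar), over elimination and over participation by the C4 oxygen. The oxygen shift leads to a tertiary cation and uses a lone pair, a better internal nucleophile than the π system of an acetyl-bearing arene; the equatorial triflate has no antiperiplanar hydrogen, the C4 substituent stays equatorial because an axial one would clash with the axial methyl of C2, and a bulky silyl ether is a poor neighbouring group where an acyloxy group would be a good one.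

Step 7
Reactants: 11
Product: 12 (1R)-1-[(2R,3S)-3-(tert-butyldimethylsilyloxy)-2-(prop-1-en-2-yl)-2,3-dihydrobenzofuran-5-yl]ethanol
Conditions: RuCl[(R,R)-TsDPEN](p-cymene) (1 mol%), HCO2H/Et3N (5:2), EtOAc, rt
Reagents that add atoms: none
Why: Noyori asymmetric transfer hydrogenation of an aryl methyl ketone; the (R,R)-TsDPEN ruthenium hydride gives (R)-1-arylethanols by outer-sphere hydride transfer, which does not engage the isolated alkene, and the remote ring stereocentres leave catalyst control undisturbed.

Step 8
Reactants: 12
Product: 13 (2R,3S)-5-[(1R)-1-hydroxyethyl]-2-(prop-1-en-2-yl)-2,3-dihydrobenzofuran-3-ol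
Conditions: TBAF, AcOH, THF, 0 °C to rt
Reagents that add atoms: none
Why: Fluoride cleavage of a silyl ether; buffering with acetic acid keeps the medium near neutral, so the C3 alcohol is neither ionised (acid) nor eliminated towards the benzofuran (base), and no stereocentre is touched.

Step 9
Reactants: 13; 14 tiglic acid [(E)-2-methylbut-2-enoic acid]
Product: 16 (2R,3S)-5-[(1R)-1-{[(2E)-2-methylbut-2-enoyl]oxy}ethyl]-2-(prop-1-en-2-yl)-2,3-dihydrobenzofuran-3-yl (2E)-2-methylbut-2-enoate, via mixed anhydride 15 (not isolated)
Conditions: 14 (3 equiv), 2,4,6-trichlorobenzoyl chloride, Et3N, toluene, rt; then 13, DMAP, rt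
Reagents that add atoms: none
Why: Yamaguchi esterification: 14 is activated as mixed anhydride 15, which DMAP converts into the acylpyridinium that acylates both hydroxyls; only O–acyl bonds form, so the three stereocentres are untouched, and the E-tiglate is the thermodynamically preferred geometry and should not isomerise.

Step 10
Reactants: 16
Product: 18 (2R,3S)-2-(3-oxoprop-1-en-2-yl)-5-[(1R)-1-{[(2E)-2-methylbut-2-enoyl]oxy}ethyl]-2,3-dihydrobenzofuran-3-yl (2E)-2-methylbut-2-enoate, via allylic alcohol 17 (not isolated)
Conditions: SeO2 (cat.), t-BuOOH, CH2Cl2, rt; then (crude, after aqueous wash) Dess–Martin periodinane, NaHCO3, CH2Cl2, 0 °C to rt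
Reagents that add atoms: selenium dioxide, O=[Se]=O; tert-butyl hydroperoxide, CC(C)(C)OO
Why: Selenium dioxide allylic oxidation (ene reaction, then [2,3]-sigmatropic shift) should hydroxylate the methyl of the 1,1-disubstituted alkene, which is more electron-rich than the ester-conjugated tiglate alkenes and reacts at CH3 in preference to the C2 methine. Dess–Martin oxidation under bicarbonate then takes 17, together with any enal already present, to 18 without acid that could ionise the benzylic esters; no stereocentre is involved.

## Compound list

1 | 4-hydroxyacetophenone | CC(=O)c1ccc(O)cc1 | starting material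
2 | 3-chloro-3-methylbut-1-yne | C#CC(C)(C)Cl | starting material
3 | 1-[4-(2-methylbut-3-yn-2-yloxy)phenyl]ethanone | CC(=O)c1ccc(OC(C)(C)C#C)cc1 | intermediate
4 | 1-[4-hydroxy-3-(3-methylbuta-1,2-dien-1-yl)phenyl]ethanone | CC(=O)c1ccc(O)c(C=C=C(C)C)c1 | intermediate (not isolated)
5 | (6Z)-4-acetyl-6-(3-methylbut-2-en-1-ylidene)cyclohexa-2,4-dien-1-one | CC(C)=C/C=C1/C=C(C(C)=O)C=CC1=O | intermediate (not isolated)
6 | 1-(2,2-dimethyl-2H-chromen-6-yl)ethanone | CC(=O)c1ccc2OC(C)(C)C=Cc2c1 | intermediate
7 | 1-[(3R,4R)-3,4-epoxy-2,2-dimethylchroman-6-yl]ethanone | CC1(C)Oc2ccc(C(C)=O)cc2[C@H]3O[C@@H]13 | intermediate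
8 | 1-[(3R,4S)-3,4-dihydroxy-2,2-dimethylchroman-6-yl]ethanone | CC1(C)Oc2ccc(C(C)=O)cc2[C@H](O)[C@H]1O | intermediate
9 | 1-[(3R,4S)-4-(tert-butyldimethylsilyloxy)-3-hydroxy-2,2-dimethylchroman-6-yl]ethanone | CC1(C)Oc2ccc(C(C)=O)cc2[C@H](O[Si](C)(C)C(C)(C)C)[C@H]1O | intermediate
10 | (3R,4S)-6-acetyl-4-(tert-butyldimethylsilyloxy)-2,2-dimethylchroman-3-yl trifluoromethanesulfonate | CC1(C)Oc2ccc(C(C)=O)cc2[C@H](O[Si](C)(C)C(C)(C)C)[C@H]1OS(=O)(=O)C(F)(F)F | intermediate (not isolated)
11 | 1-[(2R,3S)-3-(tert-butyldimethylsilyloxy)-2-(prop-1-en-2-yl)-2,3-dihydrobenzofuran-5-yl]ethanone | C=C(C)[C@H]1Oc2ccc(C(C)=O)cc2[C@@H]1O[Si](C)(C)C(C)(C)C | intermediate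
12 | (1R)-1-[(2R,3S)-3-(tert-butyldimethylsilyloxy)-2-(prop-1-en-2-yl)-2,3-dihydrobenzofuran-5-yl]ethanol | C=C(C)[C@H]1Oc2ccc([C@@H](C)O)cc2[C@@H]1O[Si](C)(C)C(C)(C)C | intermediate
13 | (2R,3S)-5-[(1R)-1-hydroxyethyl]-2-(prop-1-en-2-yl)-2,3-dihydrobenzofuran-3-ol | C=C(C)[C@H]1Oc2ccc([C@@H](C)O)cc2[C@@H]1O | intermediate
14 | tiglic acid, (E)-2-methylbut-2-enoic acid | C/C=C(\C)C(=O)O | starting material
15 | (2E)-2-methylbut-2-enoic 2,4,6-trichlorobenzoic anhydride | C/C=C(\C)C(=O)OC(=O)c1c(Cl)cc(Cl)cc1Cl | intermediate (not isolated)
16 | (2R,3S)-5-[(1R)-1-{[(2E)-2-methylbut-2-enoyl]oxy}ethyl]-2-(prop-1-en-2-yl)-2,3-dihydrobenzofuran-3-yl (2E)-2-methylbut-2-enoate | C=C(C)[C@H]1Oc2ccc([C@@H](C)OC(=O)/C(C)=C/C)cc2[C@@H]1OC(=O)/C(C)=C/C | intermediate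
17 | (2R,3S)-2-(3-hydroxyprop-1-en-2-yl)-5-[(1R)-1-{[(2E)-2-methylbut-2-enoyl]oxy}ethyl]-2,3-dihydrobenzofuran-3-yl (2E)-2-methylbut-2-enoate | C=C(CO)[C@H]1Oc2ccc([C@@H](C)OC(=O)/C(C)=C/C)cc2[C@@H]1OC(=O)/C(C)=C/C | intermediate (not isolated)
18 | (2R,3S)-2-(3-oxoprop-1-en-2-yl)-5-[(1R)-1-{[(2E)-2-methylbut-2-enoyl]oxy}ethyl]-2,3-dihydrobenzofuran-3-yl (2E)-2-methylbut-2-enoate | C=C(C=O)[C@H]1Oc2ccc([C@@H](C)OC(=O)/C(C)=C/C)cc2[C@@H]1OC(=O)/C(C)=C/C | target

## Step count and risks

Total steps: 10. Longest linear sequence: 10 steps (1 to 18).

**Step 6 (key step).** The most likely failure is poor partitioning of the cationic intermediate. After the oxygen shift the bridged ion may return to triflate, be captured at the tertiary carbon, or lose the C2 proton to an enol ether that goes on to eliminate silanol and aromatise. A second channel is the 1,2-shift of aryl carbon C4a, which is rewarded by a silyloxy-stabilised cation and would contract the ring the wrong way.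
Fallback: starting from 9, the C3 hydroxyl would be mesylated (MsCl, Et3N) to give the isolable mesylate F1. Heating F1 in buffered aqueous acetone should bring about the same oxygen shift under solvolytic conditions, with water capturing the tertiary cation to give the tertiary alcohol F2. Dehydration of F2 with the Burgess reagent, a transformation well established for 2-(2-hydroxypropan-2-yl)dihydrobenzofurans, would then form the isopropenyl group and return to the route at 11. This separates the rearrangement from alkene formation and uses a leaving group that should ionise only with help from the ring oxygen.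

**Step 5.** Silylation may occur at the wrong oxygen or at both, because the discrimination rests on a steric difference alone and silyl groups can migrate between vicinal oxygens under basic conditions.
Fallback: starting from epoxide 7, acid-catalysed opening with 2-naphthylmethanol (camphorsulfonic acid, CH2Cl2) would place the protecting group at C4 by the regiochemistry of the epoxide itself and give the 4-(2-naphthylmethyl) ether F3. Triflation of F3 as in step 6 would give its triflate F4 (not isolated), which should contract to the ring-contracted ether F5. DDQ in wet CH2Cl2 would remove the naphthylmethyl group to give the hydroxy ketone F6, and transfer hydrogenation as in step 7 would rejoin the route at 13. This bypass is held in reserve because an alkyl ether oxygen is a better neighbouring group than a silyl ether oxygen in the key step, and its removal needs an oxidant next to the isopropenyl group.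

**Step 10.** The selenium reagent may fail to discriminate among three alkenes that all carry allylic methyl groups, over-oxidation may occur, and selenous acid may ionise the benzylic esters.
Fallback: starting from diol 13, where the isopropenyl group is the only alkene, SeO2/t-BuOOH would give the triol F7. TEMPO with PhI(OAc)2, which oxidises primary allylic alcohols in preference to secondary ones, would give the enal diol F8. Yamaguchi esterification of F8 with 14 (through 15) would then return to the route at 18.

**Step 9.** Acylation of the hindered C3 hydroxyl may be incomplete, and under forcing conditions the C3 oxygen substituent may ionise or eliminate, driven by aromatisation to the benzofuran.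
Fallback: starting from 12, the side-chain alcohol alone would be esterified with 14 under the Yamaguchi conditions to give the side-chain mono-tiglate F9. HF·pyridine would then free C3 as the hydroxy mono-tiglate F10, and the C3 ester would be made last and alone with anhydride 15 and DMAP at low temperature, returning to the route at 16. Each hydroxyl then gets its own conditions, and the sensitive C3 ester is exposed to the fewest further operations.

## Further compounds

F1 | step 6 | (3R,4S)-6-acetyl-4-(tert-butyldimethylsilyloxy)-2,2-dimethylchroman-3-yl methanesulfonate | CC1(C)Oc2ccc(C(C)=O)cc2[C@H](O[Si](C)(C)C(C)(C)C)[C@H]1OS(C)(=O)=O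
F2 | step 6 | 1-[(2S,3S)-3-(tert-butyldimethylsilyloxy)-2-(2-hydroxypropan-2-yl)-2,3-dihydrobenzofuran-5-yl]ethanone | CC(C)(O)[C@H]1Oc2ccc(C(C)=O)cc2[C@@H]1O[Si](C)(C)C(C)(C)C
F3 | step 5 | 1-[(3R,4S)-3-hydroxy-2,2-dimethyl-4-(naphthalen-2-ylmethoxy)chroman-6-yl]ethanone | CC1(C)Oc2ccc(C(C)=O)cc2[C@H](OCc3ccc4ccccc4c3)[C@H]1O
F4 | step 5 | (3R,4S)-6-acetyl-2,2-dimethyl-4-(naphthalen-2-ylmethoxy)chroman-3-yl trifluoromethanesulfonate | CC1(C)Oc2ccc(C(C)=O)cc2[C@H](OCc3ccc4ccccc4c3)[C@H]1OS(=O)(=O)C(F)(F)F
F5 | step 5 | 1-[(2R,3S)-3-(naphthalen-2-ylmethoxy)-2-(prop-1-en-2-yl)-2,3-dihydrobenzofuran-5-yl]ethanone | C=C(C)[C@H]1Oc2ccc(C(C)=O)cc2[C@@H]1OCc3ccc4ccccc4c3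
F6 | step 5 | 1-[(2R,3S)-3-hydroxy-2-(prop-1-en-2-yl)-2,3-dihydrobenzofuran-5-yl]ethanone | C=C(C)[C@H]1Oc2ccc(C(C)=O)cc2[C@@H]1O
F7 | step 10 | (2R,3S)-5-[(1R)-1-hydroxyethyl]-2-(3-hydroxyprop-1-en-2-yl)-2,3-dihydrobenzofuran-3-ol | C=C(CO)[C@H]1Oc2ccc([C@@H](C)O)cc2[C@@H]1O
F8 | step 10 | 2-[(2R,3S)-3-hydroxy-5-[(1R)-1-hydroxyethyl]-2,3-dihydrobenzofuran-2-yl]prop-2-enal | C=C(C=O)[C@H]1Oc2ccc([C@@H](C)O)cc2[C@@H]1O
F9 | step 9 | (1R)-1-[(2R,3S)-3-(tert-butyldimethylsilyloxy)-2-(prop-1-en-2-yl)-2,3-dihydrobenzofuran-5-yl]ethyl (2E)-2-methylbut-2-enoate | C=C(C)[C@H]1Oc2ccc([C@@H](C)OC(=O)/C(C)=C/C)cc2[C@@H]1O[Si](C)(C)C(C)(C)C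
F10 | step 9 | (1R)-1-[(2R,3S)-3-hydroxy-2-(prop-1-en-2-yl)-2,3-dihydrobenzofuran-5-yl]ethyl (2E)-2-methylbut-2-enoate | C=C(C)[C@H]1Oc2ccc([C@@H](C)OC(=O)/C(C)=C/C)cc2[C@@H]1O
A1 | alternative 1 | (2R,3S)-2-[3-(tert-butyldimethylsilyloxy)prop-1-en-2-yl]-7-(triethylsilyl)-5-[(1R)-1-{[(2E)-2-methylbut-2-enoyl]oxy}ethyl]-2,3-dihydrobenzofuran-3-yl (2E)-2-methylbut-2-enoate | C=C(CO[Si](C)(C)C(C)(C)C)[C@H]1Oc2c([Si](CC)(CC)CC)cc([C@@H](C)OC(=O)/C(C)=C/C)cc2[C@@H]1OC(=O)/C(C)=C/C
A2 | alternative 1 | (3S,4R)-5-[(tert-butyldimethylsilyloxy)methyl]-4-[(triethylsilyl)ethynyloxy]hex-5-en-1-yn-3-yl (2E)-2-methylbut-2-enoate | C=C(CO[Si](C)(C)C(C)(C)C)[C@@H](OC#C[Si](CC)(CC)CC)[C@H](C#C)OC(=O)/C(C)=C/C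
A3 | alternative 1 | (R)-but-3-yn-2-yl (2E)-2-methylbut-2-enoate | C#C[C@@H](C)OC(=O)/C(C)=C/C
A4 | alternative 2 | 1-[(2R,3S)-3-hydroxy-2-(prop-1-en-2-yl)-2,3-dihydrobenzofuran-5-yl]ethanone | C=C(C)[C@H]1Oc2ccc(C(C)=O)cc2[C@@H]1O
A5 | alternative 2 | 1-[3-formyl-4-{[(1E)-2-methyl-3-(4,4,5,5-tetramethyl-1,3,2-dioxaborolan-2-yl)prop-1-en-1-yl]oxy}phenyl]ethanone | CC(=O)c1ccc(O/C=C(\C)CB2OC(C)(C)C(C)(C)O2)c(C=O)c1
A6 | alternative 3 | 1-[(2R,3S)-3-(tert-butyldimethylsilyloxy)-2-(trimethylsilylethynyl)-2,3-dihydrobenzofuran-5-yl]ethanone | C[Si](C)(C)C#C[C@H]1Oc2ccc(C(C)=O)cc2[C@@H]1O[Si](C)(C)C(C)(C)C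
A7 | alternative 3 | 5-acetyl-2H-pyran-2-one | CC(=O)C1=COC(=O)C=C1
A8 | alternative 3 | tert-butyl(dimethyl){[(2R,3S)-5-(trimethylsilyloxy)-2-(trimethylsilylethynyl)-2,3-dihydrofuran-3-yl]oxy}silane | C[Si](C)(C)C#C[C@H]1OC(O[Si](C)(C)C)=C[C@@H]1O[Si](C)(C)C(C)(C)C
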